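**Plan**

- Locants: ring A a1 C–OMe, a2 C–H, a3 C–Me, a4 C–C(=O), a5 C–O (ether), a6 C–CH2OH; ring B b1 ether O, b2 ester O, b3 Me, b4 OH, b5 lactone C=O, b6 lactol carbon.
- Cuts, last bond first: the lactol O–H (resolved through an acylal), the five-membered lactol ring (from b6 acetal and b5 methyl ester), the seven-membered lactone at the a4 C(=O)–O(b2) bond, and the a4–CO2H bond (from a4–Br).
- Ring A is then cut at a1–a6, a4–a5 and a1–a2. It is a 1,3-dioxygenated arene (O at a1 and a5, the a6 carbon between them), which is the pattern a vinylketene and an ynol ether give, so the hindered a5–O–b1 oxygen can sit on an sp carbon before ring A exists.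
- The ynol ether is cut at O–C(sp) into the fully substituted ring B phenol and a 1,1-dibromoalkene; ring B comes from methyl 2,4-dihydroxy-3-methylbenzoate by oxygenation at C5 and formylation at C6.
- Forward: ring B is elaborated, alkynylated on the b1 oxygen, ring A is grown on that oxygen, a4 is brominated and carboxylated, the seven-membered lactone is closed, then the lactol ring.
- Stereochemistry: the only stereocentre (lactol carbon, R) is set last by catalyst-controlled acylation of the equilibrating lactol and released by a lipase.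

Key step: step 9

Assumption: the lactol carbon of a 3-hydroxyphthalide racemises through its ring-opened formyl acid when base or aqueous acid is present, so the (R) configuration is locked as an acylal and freed only in the last step under neutral non-aqueous conditions, in which the free lactol is taken to hold its configuration.

**Route**

Step 1
Reactants: 1 methyl 2,4-dihydroxy-3-methylbenzoate
Product: 2 methyl 5-formyl-2,4-dihydroxy-3-methylbenzoate
Conditions: Cl2CHOMe, TiCl4, CH2Cl2, 0 °C to rt; aq. HCl
Reagents that add atoms: dichloromethyl methyl ether, COC(Cl)Cl; water, O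
Why: Rieche formylation, in which the titanium-activated dichloromethyl ether attacks the only position that is ortho and para to the two hydroxyls (C5, the future b1), C3 being blocked by methyl and C6 being meta to both donors.

Step 2
Reactants: 2 methyl 5-formyl-2,4-dihydroxy-3-methylbenzoate
Product: 3 methyl 2,4-bis(benzyloxy)-5-formyl-3-methylbenzoate
Conditions: BnBr, K2CO3, DMF, 60 °C
Reagents that add atoms: benzyl bromide, BrCc1ccccc1
Why: Williamson ether synthesis, in which both chelated phenoxides are alkylated in warm DMF to give the b2 and b4 benzyl ethers that should last until the hydrogenolysis.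

Step 3
Reactants: 3 methyl 2,4-bis(benzyloxy)-5-formyl-3-methylbenzoate
Product: 5 methyl 2,4-bis(benzyloxy)-5-hydroxy-3-methylbenzoate, via aryl formate 4 (not isolated)
Conditions: mCPBA, CH2Cl2, 0 °C to rt; aq. NaHCO3 wash; then MeOH, Et3N (cat.), rt
Reagents that add atoms: 3-chloroperbenzoic acid, OOC(=O)c1cccc(Cl)c1
Why: Baeyer–Villiger (Dakin-type) oxidation, in which the electron-rich 2,4-dialkoxyaryl group migrates in preference to hydride and amine-catalysed methanolysis of the aryl formate frees the b1 phenol without touching the flanked methyl ester.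

Step 4
Reactants: 5 methyl 2,4-bis(benzyloxy)-5-hydroxy-3-methylbenzoate
Product: 6 methyl 4,6-bis(benzyloxy)-2-formyl-3-hydroxy-5-methylbenzoate
Conditions: MgCl2, Et3N, (CH2O)n, MeCN, reflux
Reagents that add atoms: paraformaldehyde (as formaldehyde), C=O
Why: Casnati–Skattebøl ortho-formylation, in which the magnesium phenoxide delivers formaldehyde to its only free ortho carbon (b6) and a second formaldehyde oxidises the chelated benzylic alkoxide by Oppenauer-type hydride transfer, which is expected to outrun lactonisation onto the neighbouring ester.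

Step 5
Reactants: 6 methyl 4,6-bis(benzyloxy)-2-formyl-3-hydroxy-5-methylbenzoate
Product: 7 methyl 4,6-bis(benzyloxy)-2-(dimethoxymethyl)-3-hydroxy-5-methylbenzoate
Conditions: HC(OMe)3, MeOH, PPTS (cat.), rt; Et3N quench
Reagents that add atoms: trimethyl orthoformate, COC(OC)OC; methanol, CO
Why: acid-catalysed acetalisation with the orthoformate as dehydrating agent masks the aldehyde, which would be photoactive in the key step, while benzyl ethers, ester and phenol are inert and the open acetal is the kinetic product over the cyclic pseudo-ester.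

Step 6
Reactants: 8 (tert-butyldimethylsilyloxy)acetaldehyde
Product: 9 tert-butyl[(3,3-dibromoprop-2-en-1-yl)oxy]dimethylsilane
Conditions: CBr4, PPh3, Zn, CH2Cl2, rt
Reagents that add atoms: carbon tetrabromide, BrC(Br)(Br)Br
Why: Corey–Fuchs (Ramirez) dibromoolefination, in which the ylide made from CBr4, PPh3 and Zn converts the aldehyde into the gem-dibromoalkene without releasing a brominating phosphorane that could attack the silyl ether.

Step 7
Reactants: 7 methyl 4,6-bis(benzyloxy)-2-(dimethoxymethyl)-3-hydroxy-5-methylbenzoate; 9 tert-butyl[(3,3-dibromoprop-2-en-1-yl)oxy]dimethylsilane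
Product: 11 methyl 4,6-bis(benzyloxy)-3-{[3-(tert-butyldimethylsilyloxy)prop-1-yn-1-yl]oxy}-2-(dimethoxymethyl)-5-methylbenzoate, via (Z)-bromoenol ether 10 (not isolated)
Conditions: 9 (1.5 equiv), CuI (10 mol%), 2,2'-bipyridine (20 mol%), K3PO4, toluene, 110 °C; then KOt-Bu, 1,4-dioxane, rt
Reagents that add atoms: none
Why: CuI-catalysed Ullmann-type vinylic C–O coupling of a phenol with a 1,1-dibromoalkene, in which the C–Br bond trans to the alkyl group reacts first to give the (Z)-bromoenol ether, whose anti-periplanar H and Br are then removed by KOt-Bu (E2) to give the ynol ether, while acetal, benzyl ethers, silyl ether and the flanked ester tolerate both bases.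

Step 8
Reactants: 12 3-methylbut-3-en-2-one
Product: 14 1-diazo-3-methylbut-3-en-2-one, via trifluoroacetyl diketone 13 (not isolated)
Conditions: LiN(SiMe3)2, THF, −78 °C; CF3CO2CH2CF3; aq. HCl work-up; then 4-acetamidobenzenesulfonyl azide, Et3N, H2O, MeCN, rt
Reagents that add atoms: 4-acetamidobenzenesulfonyl azide, CC(=O)Nc1ccc(cc1)S(=O)(=O)N=[N+]=[N-]; 2,2,2-trifluoroethyl trifluoroacetate, FC(F)(F)COC(=O)C(F)(F)F (its trifluoroacetyl group is held only in 13)
Why: detrifluoroacetylative diazo transfer, in which kinetic enolisation at the methyl group and trifluoroacetylation give a 1,3-diketone that accepts the diazo group from the sulfonyl azide and loses the trifluoroacetyl group as the N-sulfonyl amide, a sequence that avoids conjugate addition to the enone.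

Step 9
Reactants: 11 methyl 4,6-bis(benzyloxy)-3-{[3-(tert-butyldimethylsilyloxy)prop-1-yn-1-yl]oxy}-2-(dimethoxymethyl)-5-methylbenzoate; 14 1-diazo-3-methylbut-3-en-2-one
Product: 19 methyl 4,6-bis(benzyloxy)-3-[2-(tert-butyldimethylsilyloxymethyl)-3-hydroxy-5-methylphenoxy]-2-(dimethoxymethyl)-5-methylbenzoate, via isopropenylketene 15 (not isolated), via 4-vinylcyclobutenone 16 (not isolated), via dienylketene 17 (not isolated), via cyclohexadienone 18 (not isolated)
Conditions: 14 (1.5 equiv), hν (300 nm, Pyrex), ClCH2CH2Cl, rt; then 80 °C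
Reagents that add atoms: none
Why: Light at 300 nm expels N2 from 14 and Wolff rearrangement gives isopropenylketene 15, which adds across the ynol ether in a regioselective [2+2] cycloaddition to 4-vinylcyclobutenone 16 (bonds a1–a6 and a4–a5). Four-electron electrocyclic opening of 16 (light or 80 °C) gives dienylketene 17, whose six-electron electrocyclisation forms a1–a2 and closes the six-membered carbocycle ring A as dienone 18, which tautomerises to phenol 19. The closest known reaction is the Danheiser benzannulation of photochemically generated vinylketenes with alkoxy- and siloxyalkynes, applied here to an aryloxyalkyne. No stereocentre remains, because the sp3 carbon of 16 becomes the aromatic carbon a4. The step needs one regiochemistry of the [2+2], which the polarised ynol ether secures: its nucleophilic carbon bearing CH2OTBS bonds to the ketene carbonyl carbon, so the aryloxy carbon becomes a5 and the new hydroxyl appears at a1 with a6 between them. The hindered a5–O–b1 bond is therefore never made at an arene, and the ester, acetal, benzyl ethers and silyl ether are expected to be inert to the ketene.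

Step 10
Reactants: 19 methyl 4,6-bis(benzyloxy)-3-[2-(tert-butyldimethylsilyloxymethyl)-3-hydroxy-5-methylphenoxy]-2-(dimethoxymethyl)-5-methylbenzoate
Product: 20 methyl 4,6-bis(benzyloxy)-3-[6-bromo-2-(tert-butyldimethylsilyloxymethyl)-3-hydroxy-5-methylphenoxy]-2-(dimethoxymethyl)-5-methylbenzoate
Conditions: NBS (1.0 equiv), MeCN, −20 °C to 0 °C, dark
Reagents that add atoms: N-bromosuccinimide, O=C1CCC(=O)N1Br
Why: electrophilic aromatic bromination, which can only occur on ring A and is expected to favour a4 because it is para to the free hydroxyl (the strongest donor) whereas a2 is only ortho to it, which is why the bromine is introduced before O-methylation, and which releases no acid that could harm the acetal or silyl ether.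

Step 11
Reactants: 20 methyl 4,6-bis(benzyloxy)-3-[6-bromo-2-(tert-butyldimethylsilyloxymethyl)-3-hydroxy-5-methylphenoxy]-2-(dimethoxymethyl)-5-methylbenzoate
Product: 21 methyl 4,6-bis(benzyloxy)-3-[6-bromo-2-(tert-butyldimethylsilyloxymethyl)-3-methoxy-5-methylphenoxy]-2-(dimethoxymethyl)-5-methylbenzoate
Conditions: MeI, K2CO3, acetone, 40 °C
Reagents that add atoms: iodomethane, CI
Why: Williamson O-methylation of the only free hydroxyl (a1), under carbonate conditions that leave the silyl ether, acetal and esters untouched.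

Step 12
Reactants: 21 methyl 4,6-bis(benzyloxy)-3-[6-bromo-2-(tert-butyldimethylsilyloxymethyl)-3-methoxy-5-methylphenoxy]-2-(dimethoxymethyl)-5-methylbenzoate
Product: 23 2-[2,4-bis(benzyloxy)-6-(dimethoxymethyl)-5-(methoxycarbonyl)-3-methylphenoxy]-3-(tert-butyldimethylsilyloxymethyl)-4-methoxy-6-methylbenzoic acid, via aryllithium 22 (not isolated)
Conditions: n-BuLi, THF, −78 °C; CO2; AcOH, −78 °C to rt
Reagents that add atoms: carbon dioxide, O=C=O; n-butyllithium, [Li]CCCC (its lithium is held only in 22)
Why: bromine–lithium exchange at −78 °C is much faster than addition of n-BuLi to the doubly flanked methyl ester, and carboxylation of the hindered aryllithium with CO2 gives the a4 acid, with a one-equivalent acetic acid quench that spares acetal and silyl ether.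

Step 13
Reactants: 23 2-[2,4-bis(benzyloxy)-6-(dimethoxymethyl)-5-(methoxycarbonyl)-3-methylphenoxy]-3-(tert-butyldimethylsilyloxymethyl)-4-methoxy-6-methylbenzoic acid
Product: 24 2-[2,4-dihydroxy-6-(dimethoxymethyl)-5-(methoxycarbonyl)-3-methylphenoxy]-3-(tert-butyldimethylsilyloxymethyl)-4-methoxy-6-methylbenzoic acid
Conditions: H2 (1 atm), Pd/C, EtOAc, rt; used directly
Reagents that add atoms: none
Why: catalytic hydrogenolysis cleaves both aryl benzyl ethers, while the silyl ether, acetal, methyl ester and diaryl ether are inert in ethyl acetate.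

Step 14
Reactants: 24 2-[2,4-dihydroxy-6-(dimethoxymethyl)-5-(methoxycarbonyl)-3-methylphenoxy]-3-(tert-butyldimethylsilyloxymethyl)-4-methoxy-6-methylbenzoic acid
Product: 25 depsidone (dibenzo[b,e][1,4]dioxepin-11-one) carrying a1 OMe, a3 Me, a6 CH2OTBS, b3 Me, b4 OH, b5 CO2Me, b6 CH(OMe)2
Conditions: DCC, DMAP (cat.), CH2Cl2, 0 °C to rt
Reagents that add atoms: none
Why: Steglich-type carbodiimide lactonisation, the classical depsidone closure, in which the activated a4 acid can reach only the b2 hydroxyl across the diaryl ether to close the seven-membered lactone, the b4 hydroxyl being para to the ether oxygen and hydrogen-bonded to its ester.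

Step 15
Reactants: 25 depsidone carrying a6 CH2OTBS, b5 CO2Me, b6 CH(OMe)2
Product: 27 racemic lactol (racemate of the target), via formyl ester 26 (not isolated)
Conditions: aq. H2SO4 (1 M), 1,4-dioxane, 50 °C
Reagents that add atoms: water, O
Why: acid hydrolysis cleaves the silyl ether and the dimethyl acetal, and the hydrate of the freed aldehyde attacks the neighbouring methyl ester (neighbouring-group-assisted ester hydrolysis) to close the five-membered ring as the favoured 3-hydroxyphthalide, formed as the racemate, while the hindered aryl ester of the seven-membered lactone should resist dilute acid.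

Step 16
Reactants: 27 racemic lactol
Product: 28 (R)-lactol propanoate that is also propanoylated at the a6 CH2OH (dipropanoate, b4 OH free)
Conditions: (EtCO)2O (2.2 equiv), HyperBTM (5 mol%, the antipode that gives the (R)-acylal), i-Pr2NEt, CH2Cl2, 0 °C
Reagents that add atoms: propanoic anhydride, CCC(=O)OC(=O)CC
Why: acylative dynamic kinetic resolution of a 3-hydroxyphthalide by chiral isothiourea (Lewis-base) acyl transfer, in which the amine equilibrates the lactol enantiomers through the ring-opened formyl carboxylate while the chiral acyl ammonium ion acylates only the (R)-lactol, so the catalyst sets the stereocentre (both antipodes are available), the primary alcohol is acylated as well without stereochemical consequence, and the flanked, hydrogen-bonded b4 phenol is expected to react slowest.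

Step 17
Reactants: 28 (R)-dipropanoate
Product: 29 target CNP0367167.1, (R) at the lactol carbon
Conditions: Candida antarctica lipase B (immobilised), n-BuOH, 2-methyltetrahydrofuran, 30 °C
Reagents that add atoms: none
Why: lipase-catalysed transesterification to butanol cleaves both propanoates at their acyl carbons under neutral non-aqueous conditions, so the C–O bond at the stereocentre is not broken and neither base nor water is present to open the lactol, while the hindered aryl ester of the depsidone is not a substrate.

**Compound list**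

1 | methyl 2,4-dihydroxy-3-methylbenzoate | COC(=O)c1ccc(O)c(C)c1O | starting material
2 | methyl 5-formyl-2,4-dihydroxy-3-methylbenzoate | COC(=O)c1cc(C=O)c(O)c(C)c1O | intermediate
3 | methyl 2,4-bis(benzyloxy)-5-formyl-3-methylbenzoate | COC(=O)c1cc(C=O)c(OCc2ccccc2)c(C)c1OCc1ccccc1 | intermediate
4 | methyl 2,4-bis(benzyloxy)-5-(formyloxy)-3-methylbenzoate (aryl formate, not isolated) | COC(=O)c1cc(OC=O)c(OCc2ccccc2)c(C)c1OCc1ccccc1 | intermediate
5 | methyl 2,4-bis(benzyloxy)-5-hydroxy-3-methylbenzoate | COC(=O)c1cc(O)c(OCc2ccccc2)c(C)c1OCc1ccccc1 | intermediate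
6 | methyl 4,6-bis(benzyloxy)-2-formyl-3-hydroxy-5-methylbenzoate | COC(=O)c1c(C=O)c(O)c(OCc2ccccc2)c(C)c1OCc1ccccc1 | intermediate
7 | methyl 4,6-bis(benzyloxy)-2-(dimethoxymethyl)-3-hydroxy-5-methylbenzoate (ring B phenol: b1 OH, b2 OBn, b3 Me, b4 OBn, b5 CO2Me, b6 CH(OMe)2) | COC(=O)c1c(C(OC)OC)c(O)c(OCc2ccccc2)c(C)c1OCc1ccccc1 | intermediate
8 | (tert-butyldimethylsilyloxy)acetaldehyde | CC(C)(C)[Si](C)(C)OCC=O | starting material
9 | tert-butyl[(3,3-dibromoprop-2-en-1-yl)oxy]dimethylsilane | CC(C)(C)[Si](C)(C)OCC=C(Br)Br | intermediate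
10 | methyl 4,6-bis(benzyloxy)-3-{[(Z)-1-bromo-3-(tert-butyldimethylsilyloxy)prop-1-en-1-yl]oxy}-2-(dimethoxymethyl)-5-methylbenzoate (not isolated) | CC(C)(C)[Si](C)(C)OC/C=C(\Br)Oc1c(OCc2ccccc2)c(C)c(OCc2ccccc2)c(C(=O)OC)c1C(OC)OC | intermediate
11 | methyl 4,6-bis(benzyloxy)-3-{[3-(tert-butyldimethylsilyloxy)prop-1-yn-1-yl]oxy}-2-(dimethoxymethyl)-5-methylbenzoate (ring B aryl ynol ether) | CC(C)(C)[Si](C)(C)OCC#COc1c(OCc2ccccc2)c(C)c(OCc2ccccc2)c(C(=O)OC)c1C(OC)OC | intermediate
12 | 3-methylbut-3-en-2-one | CC(=C)C(C)=O | starting material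
13 | 1,1,1-trifluoro-5-methylhex-5-ene-2,4-dione (not isolated) | CC(=C)C(=O)CC(=O)C(F)(F)F | intermediate
14 | 1-diazo-3-methylbut-3-en-2-one | CC(=C)C(=O)C=[N+]=[N-] | intermediate
15 | 3-methylbuta-1,3-dien-1-one (isopropenylketene, not isolated) | CC(=C)C=C=O | intermediate
16 | methyl 4,6-bis(benzyloxy)-3-{[2-(tert-butyldimethylsilyloxymethyl)-3-oxo-4-(prop-1-en-2-yl)cyclobut-1-en-1-yl]oxy}-2-(dimethoxymethyl)-5-methylbenzoate (racemic, not isolated) | CC(=C)C1C(=O)C(CO[Si](C)(C)C(C)(C)C)=C1Oc1c(OCc2ccccc2)c(C)c(OCc2ccccc2)c(C(=O)OC)c1C(OC)OC | intermediate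
17 | methyl 4,6-bis(benzyloxy)-3-{[(3E)-2-(tert-butyldimethylsilyloxymethyl)-5-methyl-1-oxohexa-1,3,5-trien-3-yl]oxy}-2-(dimethoxymethyl)-5-methylbenzoate (dienylketene, not isolated) | CC(=C)/C=C(/Oc1c(OCc2ccccc2)c(C)c(OCc2ccccc2)c(C(=O)OC)c1C(OC)OC)C(CO[Si](C)(C)C(C)(C)C)=C=O | intermediate
18 | methyl 4,6-bis(benzyloxy)-3-{[2-(tert-butyldimethylsilyloxymethyl)-5-methyl-3-oxocyclohexa-1,5-dien-1-yl]oxy}-2-(dimethoxymethyl)-5-methylbenzoate (not isolated) | CC1=CC(Oc2c(OCc3ccccc3)c(C)c(OCc3ccccc3)c(C(=O)OC)c2C(OC)OC)=C(CO[Si](C)(C)C(C)(C)C)C(=O)C1 | intermediate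
19 | methyl 4,6-bis(benzyloxy)-3-[2-(tert-butyldimethylsilyloxymethyl)-3-hydroxy-5-methylphenoxy]-2-(dimethoxymethyl)-5-methylbenzoate (a1 OH, a3 Me, a5 OAr, a6 CH2OTBS) | Oc1cc(C)cc(Oc2c(OCc3ccccc3)c(C)c(OCc3ccccc3)c(C(=O)OC)c2C(OC)OC)c1CO[Si](C)(C)C(C)(C)C | intermediate
20 | methyl 4,6-bis(benzyloxy)-3-[6-bromo-2-(tert-butyldimethylsilyloxymethyl)-3-hydroxy-5-methylphenoxy]-2-(dimethoxymethyl)-5-methylbenzoate (Br at a4) | Oc1cc(C)c(Br)c(Oc2c(OCc3ccccc3)c(C)c(OCc3ccccc3)c(C(=O)OC)c2C(OC)OC)c1CO[Si](C)(C)C(C)(C)C | intermediate
21 | methyl 4,6-bis(benzyloxy)-3-[6-bromo-2-(tert-butyldimethylsilyloxymethyl)-3-methoxy-5-methylphenoxy]-2-(dimethoxymethyl)-5-methylbenzoate | COc1cc(C)c(Br)c(Oc2c(OCc3ccccc3)c(C)c(OCc3ccccc3)c(C(=O)OC)c2C(OC)OC)c1CO[Si](C)(C)C(C)(C)C | intermediate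
22 | aryllithium from 21, lithium at a4 in place of bromine (not isolated) | COc1cc(C)c([Li])c(Oc2c(OCc3ccccc3)c(C)c(OCc3ccccc3)c(C(=O)OC)c2C(OC)OC)c1CO[Si](C)(C)C(C)(C)C | intermediate
23 | 2-[2,4-bis(benzyloxy)-6-(dimethoxymethyl)-5-(methoxycarbonyl)-3-methylphenoxy]-3-(tert-butyldimethylsilyloxymethyl)-4-methoxy-6-methylbenzoic acid | COc1cc(C)c(C(=O)O)c(Oc2c(OCc3ccccc3)c(C)c(OCc3ccccc3)c(C(=O)OC)c2C(OC)OC)c1CO[Si](C)(C)C(C)(C)C | intermediate
24 | 2-[2,4-dihydroxy-6-(dimethoxymethyl)-5-(methoxycarbonyl)-3-methylphenoxy]-3-(tert-butyldimethylsilyloxymethyl)-4-methoxy-6-methylbenzoic acid | COc1cc(C)c(C(=O)O)c(Oc2c(O)c(C)c(O)c(C(=O)OC)c2C(OC)OC)c1CO[Si](C)(C)C(C)(C)C | intermediate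
25 | depsidone with a1 OMe, a3 Me, a6 CH2OTBS, b3 Me, b4 OH, b5 CO2Me, b6 CH(OMe)2 | COc1cc(C)c2c(c1CO[Si](C)(C)C(C)(C)C)Oc1c(c(C)c(O)c(C(=O)OC)c1C(OC)OC)OC2=O | intermediate
26 | depsidone with a6 CH2OH, b4 OH, b5 CO2Me, b6 CHO (formyl ester, not isolated) | COc1cc(C)c2c(c1CO)Oc1c(c(C)c(O)c(C(=O)OC)c1C=O)OC2=O | intermediate
27 | racemic lactol (racemate of the target) | COc1cc(C)c2c(c1CO)Oc1c(c(C)c(O)c3c1C(O)OC3=O)OC2=O | intermediate
28 | (R)-lactol propanoate with a6 CH2O-propanoyl and free b4 OH | COc1cc(C)c2c(c1COC(=O)CC)Oc1c(c(C)c(O)c3c1[C@H](OC(=O)CC)OC3=O)OC2=O | intermediate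
29 | target CNP0367167.1: depsidone with a1 OMe, a3 Me, a6 CH2OH, b3 Me, b4 OH and the b5/b6-fused γ-lactone bearing OH at the (R)-configured b6 carbon | COc1cc(C)c2c(c1CO)Oc1c(c(C)c(O)c3c1[C@H](O)OC3=O)OC2=O | target

**Totals and risks**

Total step count: 17. Longest linear sequence: 15 steps (steps 1–5, 7, 9–17).

Steps most likely to fail:

Step 9. The ring B chromophore may absorb light in competition with the diazoketone, and the aryloxyalkyne is a weaker nucleophile than an alkoxyalkyne, so ketene dimerisation or photodecomposition of the ynol ether may outrun the [2+2] cycloaddition. The fallback sets out from 11 and returns at 19. The same vinylketene 15 is generated without light by reversible four-electron ring opening of 3-methylcyclobut-2-enone F1, a known cyclobutenone obtained from 3-ethoxycyclobut-2-enone with MeLi and acidic work-up. Heating 11 with F1 in toluene at 80–110 °C should lead through 16, 17 and 18 to 19 as in the thermal Danheiser benzannulation.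

Step 16. Acylation of the lactol, which is crowded by the neighbouring b1 aryloxy group, may proceed with poor enantiomer discrimination or faster than the lactol racemises, and the b4 phenol may be acylated in competition. The fallback sets out from 27 and returns at 28. Non-selective propanoylation of 27 ((EtCO)2O, Et3N, DMAP (cat.), CH2Cl2) should give the racemic dipropanoate F4, which is resolved by preparative supercritical-fluid chromatography on a chiral stationary phase; the (R)-enantiomer is 28. The (S)-antipode can be deacylated with the lipase and returned to 27 for recycling.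

Step 7. Coupling at the b1 phenol, which is flanked on both sides, may be slow, so that decomposition of the dibromoalkene or a second substitution to a ketene acetal competes, and the elimination base may attack the ester. The fallback sets out from 7 and returns at 11 by the trichloroethylene route to ynol ethers. Treatment of 7 with KH and trichloroethylene in THF should give the (E)-1,2-dichlorovinyl ether F2. n-BuLi (2.2 equiv) in THF at −78 °C, where the doubly flanked ester is expected to survive, eliminates and exchanges the chlorines to the lithium aryloxyacetylide, which is trapped with paraformaldehyde to give methyl 4,6-bis(benzyloxy)-2-(dimethoxymethyl)-3-[(3-hydroxyprop-1-yn-1-yl)oxy]-5-methylbenzoate F3. Silylation of F3 (TBSCl, imidazole, DMF) gives 11.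

Further compounds
F1 | step 9 | 3-methylcyclobut-2-en-1-one | CC1=CC(=O)C1
F2 | step 7 | methyl 4,6-bis(benzyloxy)-3-{[(E)-1,2-dichloroethenyl]oxy}-2-(dimethoxymethyl)-5-methylbenzoate | Cl/C=C(/Cl)Oc1c(OCc2ccccc2)c(C)c(OCc2ccccc2)c(C(=O)OC)c1C(OC)OC
F3 | step 7 | methyl 4,6-bis(benzyloxy)-2-(dimethoxymethyl)-3-[(3-hydroxyprop-1-yn-1-yl)oxy]-5-methylbenzoate | OCC#COc1c(OCc2ccccc2)c(C)c(OCc2ccccc2)c(C(=O)OC)c1C(OC)OC
F4 | step 16 | racemic lactol propanoate with a6 CH2O-propanoyl (racemate of 28) | COc1cc(C)c2c(c1COC(=O)CC)Oc1c(c(C)c(O)c3c1C(OC(=O)CC)OC3=O)OC2=O
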